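The oxane ring is cut at O1–C6. C6 is a fully substituted ether carbon bearing a methyl group and the dienyl arm, and the first carbon of that arm can be held at the aldehyde oxidation level. Anodic oxidation of a methyl enol ether therefore lets the C2 tertiary hydroxyl attack C6 of the derived radical cation; this closes the oxane, sets C6 and delivers the arm carbon as a dimethyl acetal in one operation. The precursor is the open-chain bromohydrin (3S)-3-bromo-7-methoxy-2,6-dimethylhept-6-en-2-ol, whose bromine stereocentre comes from an L-amino acid. Acetal hydrolysis, Takai iodo-olefination and Suzuki coupling with a cyclohexyl (E)-alkenylboronate complete the diene.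

Key step: step 8

Remark: enol ethers 7 and 8 are carried as E/Z mixtures, since both isomers give the same radical cation; names and SMILES show the 6E isomer.

**Eastern half**

Step 1
Reactants: 1 (2S)-2-aminohex-5-enoic acid (L-homoallylglycine)
Product: 2 (2S)-2-bromohex-5-enoic acid
Conditions: NaNO2, KBr, 1 M aq HBr, −10 to 0 °C
Reagents that add atoms: potassium bromide, [K+].[Br-]; hydrobromic acid, Br
Why: Diazotisation of the α-amino acid (bromodeamination) should go with retention, because the α-carboxylate displaces nitrogen to an α-lactone that bromide then opens (two inversions), so the S amino acid gives the S bromide, and the remote terminal alkene is inert to cold dilute nitrous acid.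

Step 2
Reactants: 2 (2S)-2-bromohex-5-enoic acid
Product: 3 methyl (2S)-2-bromohex-5-enoate
Conditions: Me3SiCHN2, MeOH/toluene, 0 °C to rt
Reagents that add atoms: trimethylsilyldiazomethane, C[Si](C)(C)C=[N+]=[N-]
Why: Esterification with trimethylsilyldiazomethane is neutral and free of halide, so the α-bromo centre cannot epimerise by enolisation or by bromide exchange.

Step 3
Reactants: 3 methyl (2S)-2-bromohex-5-enoate
Product: 4 (3S)-3-bromo-2-methylhept-6-en-2-ol
Conditions: MeMgBr (2.3 equiv), THF, −78 to −20 °C; aq NH4Cl at −20 °C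
Reagents that add atoms: methylmagnesium bromide, C[Mg]Br
Why: Double Grignard addition to the activated α-bromo ester should give the tertiary carbinol, and the cold magnesium bromohydrinate neither closes to the epoxide nor rearranges, so the C–Br centre is untouched.

Step 4
Reactants: 4 (3S)-3-bromo-2-methylhept-6-en-2-ol
Product: 5 (5S)-5-bromo-6-hydroxy-6-methylheptan-2-one
Conditions: PdCl2 (10 mol%), CuCl, O2 (1 atm), DMF/H2O (7:1), rt
Reagents that add atoms: water, O
Why: Tsuji–Wacker oxidation should convert the terminal alkene into the methyl ketone with Markovnikov selectivity; the secondary bromide and the tertiary alcohol are inert, and any cyclic enol ether from internal oxypalladation hydrolyses to the same δ-hydroxy ketone.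

Step 5
Reactants: 5 (5S)-5-bromo-6-hydroxy-6-methylheptan-2-one
Product: 6 (5S)-5-bromo-6-methyl-6-(trimethylsilyloxy)heptan-2-one
Conditions: 1-(trimethylsilyl)imidazole, CH2Cl2, rt
Reagents that add atoms: 1-(trimethylsilyl)imidazole, C[Si](C)(C)n1ccnc1
Why: O-Silylation with the N-silylimidazole caps the tertiary hydroxyl of the open-chain hydroxy ketone without a base that could close the epoxide and without enolising the ketone, which is needed before the basic ylide of the next step.

Step 6
Reactants: 6 (5S)-5-bromo-6-methyl-6-(trimethylsilyloxy)heptan-2-one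
Product: 7 {[(3S,6E)-3-bromo-7-methoxy-2,6-dimethylhept-6-en-2-yl]oxy}(trimethyl)silane
Conditions: Ph3P(CH2OMe)Cl, KN(SiMe3)2, THF, 0 °C; then 6, −78 to 0 °C
Reagents that add atoms: (methoxymethyl)triphenylphosphonium chloride, COC[P+](c1ccccc1)(c1ccccc1)c1ccccc1.[Cl-]
Why: Wittig methoxymethylenation of the methyl ketone should give the enol ether, since the preformed ylide adds to the ketone at low temperature faster than it can eliminate the hindered secondary bromide, and the E/Z ratio does not matter.

Step 7
Reactants: 7 {[(3S,6E)-3-bromo-7-methoxy-2,6-dimethylhept-6-en-2-yl]oxy}(trimethyl)silane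
Product: 8 (3S,6E)-3-bromo-7-methoxy-2,6-dimethylhept-6-en-2-ol
Conditions: Bu4NF, AcOH (1:1), THF, 0 °C
Reagents that add atoms: none
Why: Fluoride-mediated desilylation buffered with acetic acid should free the tertiary alcohol without an alkoxide long-lived enough to close the bromohydrin to the epoxide and without acid strong enough to hydrolyse the enol ether.

Step 8
Reactants: 8 (3S,6E)-3-bromo-7-methoxy-2,6-dimethylhept-6-en-2-ol
Product: 9 (3S,6R)-3-bromo-6-(dimethoxymethyl)-2,2,6-trimethyloxane
Conditions: reticulated vitreous carbon anode, Pt cathode, undivided cell, constant current (8 mA, 2.2 F/mol), 0.1 M LiClO4, 2,6-lutidine, MeOH/THF (3:7), rt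
Reagents that add atoms: methanol, CO
Why: One-electron oxidation at the anode converts the electron-rich enol ether, which is oxidised well below the alcohol and the alkyl bromide, into a radical cation whose methyl-bearing carbon C6 is attacked by the tertiary hydroxyl, after which the α-methoxy radical is oxidised again and the oxocarbenium ion is captured by methanol as the dimethyl acetal. The closest known reaction type is the anodic coupling of enol ether radical cations with tethered alcohol nucleophiles, which builds tetrahydrofurans and tetrahydropyrans with fully substituted ether carbons. The oxane ring closes in the 6-exo-trig mode, helped by the gem-dimethyl group at C2. The new C6 centre should be set by a chair-like transition state with the C3 bromine and the methoxymethylene arm equatorial and the C6 methyl axial, the arm avoiding the axial site because of the syn-axial C2 methyl, which gives 6R from 3S. The step needs chemoselectivity, cyclisation before methanol traps the radical cation, which the low methanol content and the Thorpe–Ingold effect should secure, and facial selectivity relative to C3, which rests only on the modest equatorial preference of bromine, so the C6 epimer is the expected by-product. 2,6-Lutidine buffers the anolyte, and the platinum cathode evolves hydrogen at a potential too mild to reduce the C–Br bond or to build up methoxide that would close the bromohydrin to an epoxide.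

Step 9
Reactants: 9 (3S,6R)-3-bromo-6-(dimethoxymethyl)-2,2,6-trimethyloxane
Product: 10 (2R,5S)-5-bromo-2,6,6-trimethyloxane-2-carbaldehyde
Conditions: CF3CO2H/H2O (9:1), CH2Cl2, 0 °C to rt
Reagents that add atoms: water, O
Why: Acid-catalysed acetal hydrolysis should free the aldehyde; its α-carbon is quaternary, so nothing can epimerise, and the oxane ether and the secondary bromide are stable to acid.

Step 10
Reactants: 10 (2R,5S)-5-bromo-2,6,6-trimethyloxane-2-carbaldehyde
Product: 11 (3S,6R)-3-bromo-6-[(E)-2-iodoethenyl]-2,2,6-trimethyloxane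
Conditions: CHI3, CrCl2, THF, 0 °C to rt, dark
Reagents that add atoms: iodoform, IC(I)I
Why: Takai olefination, in which the geminal dichromium species from iodoform adds to the hindered aldehyde and eliminates to the E-iodoalkene; divalent chromium should not reduce an unactivated secondary bromide under these conditions.

**Western half**

Step 11
Reactants: 12 1,4-dioxaspiro[4.5]decane-8-carbaldehyde
Product: 13 8-ethynyl-1,4-dioxaspiro[4.5]decane
Conditions: dimethyl (1-diazo-2-oxopropyl)phosphonate, K2CO3, MeOH, 0 °C to rt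
Reagents that add atoms: dimethyl (1-diazo-2-oxopropyl)phosphonate, COP(=O)(OC)C(=[N+]=[N-])C(C)=O
Why: Ohira–Bestmann (Seyferth–Gilbert) homologation should convert the aldehyde into the terminal alkyne under carbonate conditions that leave the ketal alone, and the α-carbon is not stereogenic.

Step 12
Reactants: 13 8-ethynyl-1,4-dioxaspiro[4.5]decane
Product: 14 2-[(E)-2-(1,4-dioxaspiro[4.5]decan-8-yl)prop-1-en-1-yl]-4,4,5,5-tetramethyl-1,3,2-dioxaborolane
Conditions: CuCl (10 mol%), Xantphos (10 mol%), NaOtBu, B2pin2, MeI, THF, rt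
Reagents that add atoms: bis(pinacolato)diboron, CC1(C)OB(OC1(C)C)B1OC(C)(C)C(C)(C)O1; iodomethane, CI
Why: Copper-catalysed methylboration of a terminal alkyne, in which a boryl–copper species adds syn with boron at the terminal carbon and the alkenylcopper is methylated with retention, so methyl and boron end up cis and the ring trans to boron (E).

Step 13
Reactants: 14 2-[(E)-2-(1,4-dioxaspiro[4.5]decan-8-yl)prop-1-en-1-yl]-4,4,5,5-tetramethyl-1,3,2-dioxaborolane
Product: 15 4-[(E)-1-(4,4,5,5-tetramethyl-1,3,2-dioxaborolan-2-yl)prop-1-en-2-yl]cyclohexan-1-one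
Conditions: 1 M aq HCl, THF, rt
Reagents that add atoms: water, O
Why: Mild acid-catalysed ketal hydrolysis should release the ketone, and pinacol alkenylboronates tolerate these conditions.

Step 14
Reactants: 15 4-[(E)-1-(4,4,5,5-tetramethyl-1,3,2-dioxaborolan-2-yl)prop-1-en-2-yl]cyclohexan-1-one
Product: 16 trimethyl({(4S)-4-[(E)-1-(4,4,5,5-tetramethyl-1,3,2-dioxaborolan-2-yl)prop-1-en-2-yl]cyclohex-1-en-1-yl}oxy)silane
Conditions: (R,R)-bis(1-phenylethyl)amine, n-BuLi, LiCl, Me3SiCl (in situ), THF, −78 °C
Reagents that add atoms: chlorotrimethylsilane, C[Si](C)(C)Cl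
Why: Enantioselective deprotonation with a chiral lithium amide and internal silyl quench desymmetrises the 4-substituted cyclohexanone, C4 becoming stereogenic through the choice of enantiotopic α-methylene; by analogy with 4-alkylcyclohexanones the (R,R)-amide should give the S enol ether (the antipodal amide gives its mirror image), and any minor enantiomer becomes a separable diastereomer after the final coupling.

Step 15
Reactants: 16 trimethyl({(4S)-4-[(E)-1-(4,4,5,5-tetramethyl-1,3,2-dioxaborolan-2-yl)prop-1-en-2-yl]cyclohex-1-en-1-yl}oxy)silane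
Product: 18 (2S,4S)-2-bromo-4-[(E)-1-(4,4,5,5-tetramethyl-1,3,2-dioxaborolan-2-yl)prop-1-en-2-yl]cyclohexan-1-one (cis), via trans-bromoketone 17 (not isolated)
Conditions: NBS, THF, −78 °C; then Bu4NBr (0.2 equiv), NaHCO3, MeCN, rt
Reagents that add atoms: N-bromosuccinimide, O=C1CCC(=O)N1Br
Why: Electrophilic bromination of the silyl enol ether fixes bromine on the enolised carbon, axial attack giving mainly the trans ketone; bromide then epimerises C2 alone by SN2 exchange, without enolisation and so without loss of the C4 information, towards the diequatorial cis isomer that a polar medium favours, which is separated while the trans isomer is returned to the equilibration.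

Step 16
Reactants: 18 (2S,4S)-2-bromo-4-[(E)-1-(4,4,5,5-tetramethyl-1,3,2-dioxaborolan-2-yl)prop-1-en-2-yl]cyclohexan-1-one
Product: 19 (1R,2S,4S)-2-bromo-1-methyl-4-[(E)-1-(4,4,5,5-tetramethyl-1,3,2-dioxaborolan-2-yl)prop-1-en-2-yl]cyclohexan-1-ol
Conditions: MeMgBr, Et2O/toluene, −78 °C; aq NH4Cl at −78 °C
Reagents that add atoms: methylmagnesium bromide, C[Mg]Br
Why: Grignard 1,2-addition under Cornforth (polar Felkin–Anh) control, in which methyl enters trans to bromine (equatorially on the diequatorial chair, or anti to an axial bromine in the flipped chair), giving the cis-bromohydrin with hydroxyl cis to bromine (1R from 2S); at −78 °C the ketone reacts far faster than the pinacol boronate.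

**Coupling**

Step 17
Reactants: 11 (3S,6R)-3-bromo-6-[(E)-2-iodoethenyl]-2,2,6-trimethyloxane; 19 (1R,2S,4S)-2-bromo-1-methyl-4-[(E)-1-(4,4,5,5-tetramethyl-1,3,2-dioxaborolan-2-yl)prop-1-en-2-yl]cyclohexan-1-ol
Product: 20 (1R,2S,4S)-2-bromo-4-{(2E,4E)-5-[(2R,5S)-5-bromo-2,6,6-trimethyloxan-2-yl]penta-2,4-dien-2-yl}-1-methylcyclohexan-1-ol
Conditions: Pd(dppf)Cl2 (5 mol%), K3PO4, THF/H2O, rt, degassed
Reagents that add atoms: none
Why: Suzuki–Miyaura coupling of the alkenyl iodide with the alkenylboronate proceeds with retention at both double bonds to give the E,E-diene, and phosphate at room temperature should spare both secondary bromides and the cis-bromohydrin, which has no anti-periplanar hydroxyl for epoxide closure.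

**Compound list**

1 | (2S)-2-aminohex-5-enoic acid (L-homoallylglycine) | N[C@@H](CCC=C)C(=O)O | starting material
2 | (2S)-2-bromohex-5-enoic acid | OC(=O)[C@@H](Br)CCC=C | intermediate
3 | methyl (2S)-2-bromohex-5-enoate | COC(=O)[C@@H](Br)CCC=C | intermediate
4 | (3S)-3-bromo-2-methylhept-6-en-2-ol | C=CCC[C@H](Br)C(C)(C)O | intermediate
5 | (5S)-5-bromo-6-hydroxy-6-methylheptan-2-one | CC(=O)CC[C@H](Br)C(C)(C)O | intermediate
6 | (5S)-5-bromo-6-methyl-6-(trimethylsilyloxy)heptan-2-one | CC(=O)CC[C@H](Br)C(C)(C)O[Si](C)(C)C | intermediate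
7 | {[(3S,6E)-3-bromo-7-methoxy-2,6-dimethylhept-6-en-2-yl]oxy}(trimethyl)silane (E/Z mixture, 6E shown) | CO/C=C(\C)CC[C@H](Br)C(C)(C)O[Si](C)(C)C | intermediate
8 | (3S,6E)-3-bromo-7-methoxy-2,6-dimethylhept-6-en-2-ol (E/Z mixture, 6E shown) | CO/C=C(\C)CC[C@H](Br)C(C)(C)O | intermediate
9 | (3S,6R)-3-bromo-6-(dimethoxymethyl)-2,2,6-trimethyloxane | COC(OC)[C@@]1(C)CC[C@H](Br)C(C)(C)O1 | intermediate
10 | (2R,5S)-5-bromo-2,6,6-trimethyloxane-2-carbaldehyde | O=C[C@@]1(C)CC[C@H](Br)C(C)(C)O1 | intermediate
11 | (3S,6R)-3-bromo-6-[(E)-2-iodoethenyl]-2,2,6-trimethyloxane | I/C=C/[C@@]1(C)CC[C@H](Br)C(C)(C)O1 | intermediate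
12 | 1,4-dioxaspiro[4.5]decane-8-carbaldehyde | O=CC1CCC2(CC1)OCCO2 | starting material
13 | 8-ethynyl-1,4-dioxaspiro[4.5]decane | C#CC1CCC2(CC1)OCCO2 | intermediate
14 | 2-[(E)-2-(1,4-dioxaspiro[4.5]decan-8-yl)prop-1-en-1-yl]-4,4,5,5-tetramethyl-1,3,2-dioxaborolane | C/C(=C\B1OC(C)(C)C(C)(C)O1)C1CCC2(CC1)OCCO2 | intermediate
15 | 4-[(E)-1-(4,4,5,5-tetramethyl-1,3,2-dioxaborolan-2-yl)prop-1-en-2-yl]cyclohexan-1-one | C/C(=C\B1OC(C)(C)C(C)(C)O1)C1CCC(=O)CC1 | intermediate
16 | trimethyl({(4S)-4-[(E)-1-(4,4,5,5-tetramethyl-1,3,2-dioxaborolan-2-yl)prop-1-en-2-yl]cyclohex-1-en-1-yl}oxy)silane | C/C(=C\B1OC(C)(C)C(C)(C)O1)[C@@H]1CC=C(O[Si](C)(C)C)CC1 | intermediate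
17 | (2R,4S)-2-bromo-4-[(E)-1-(4,4,5,5-tetramethyl-1,3,2-dioxaborolan-2-yl)prop-1-en-2-yl]cyclohexan-1-one (trans, not isolated) | C/C(=C\B1OC(C)(C)C(C)(C)O1)[C@H]1CCC(=O)[C@H](Br)C1 | intermediate
18 | (2S,4S)-2-bromo-4-[(E)-1-(4,4,5,5-tetramethyl-1,3,2-dioxaborolan-2-yl)prop-1-en-2-yl]cyclohexan-1-one (cis) | C/C(=C\B1OC(C)(C)C(C)(C)O1)[C@H]1CCC(=O)[C@@H](Br)C1 | intermediate
19 | (1R,2S,4S)-2-bromo-1-methyl-4-[(E)-1-(4,4,5,5-tetramethyl-1,3,2-dioxaborolan-2-yl)prop-1-en-2-yl]cyclohexan-1-ol | C/C(=C\B1OC(C)(C)C(C)(C)O1)[C@H]1CC[C@@](C)(O)[C@@H](Br)C1 | intermediate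
20 | (1R,2S,4S)-2-bromo-4-{(2E,4E)-5-[(2R,5S)-5-bromo-2,6,6-trimethyloxan-2-yl]penta-2,4-dien-2-yl}-1-methylcyclohexan-1-ol | C/C(=C\C=C\[C@@]1(C)CC[C@H](Br)C(C)(C)O1)[C@H]1CC[C@@](C)(O)[C@@H](Br)C1 | target

**Step count and risks**

Total steps: 17. Longest linear sequence: 11 (steps 1 to 10, then step 17); the western branch has 6 steps before the coupling.

Step 8 (anodic cyclisation). Three processes may defeat it. Methanol may trap the radical cation before the hindered tertiary hydroxyl attacks. Facial control at C6 may be weak, because bromine prefers the equatorial site only mildly. Methoxide formed at the cathode may close the bromohydrin to an epoxide. The fallback sets out from 6 and returns at 10. Wittig methylenation of ketone 6 (Ph3P=CH2) would give [(3S)-3-bromo-2,6-dimethylhept-6-en-2-yl]oxy(trimethyl)silane F1, and buffered fluoride (Bu4NF, AcOH) would free (3S)-3-bromo-2,6-dimethylhept-6-en-2-ol F2. Intramolecular oxymercuration with Hg(OCOCF3)2 (divalent mercury) is reversible, so the chair with bromine and the mercurimethyl arm equatorial should be reached under thermodynamic control, giving [(2R,5S)-5-bromo-2,6,6-trimethyloxan-2-yl]methylmercury trifluoroacetate F3. Oxidative demercuration (NaBH4, O2, DMF) would give [(2R,5S)-5-bromo-2,6,6-trimethyloxan-2-yl]methanol F4, and Dess–Martin oxidation would return to aldehyde 10.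

Step 15 (bromination and epimerisation). The thermodynamic bias towards equatorial bromine may be too small for a useful cis/trans ratio. Traces of HBr may also let bromine migrate to C6 and erode the enantiomeric purity, which already depends on the incomplete selectivity of the chiral amide in step 14. The fallback sets out from 15 and returns at 18, replacing steps 14 and 15. L-Proline-catalysed α-aminoxylation of ketone 15 with nitrosobenzene should desymmetrise it, axial attack trans to the side chain being expected, to give (2R,4S)-2-(anilinooxy)-4-[(E)-1-(4,4,5,5-tetramethyl-1,3,2-dioxaborolan-2-yl)prop-1-en-2-yl]cyclohexan-1-one F5. Excess nitrosobenzene would cleave its O–N bond to (2R,4S)-2-hydroxy-4-[(E)-1-(4,4,5,5-tetramethyl-1,3,2-dioxaborolan-2-yl)prop-1-en-2-yl]cyclohexan-1-one F6. Tf2O and 2,6-lutidine at −78 °C would give (1R,5S)-2-oxo-5-[(E)-1-(4,4,5,5-tetramethyl-1,3,2-dioxaborolan-2-yl)prop-1-en-2-yl]cyclohexyl trifluoromethanesulfonate F7. One equivalent of Bu4NBr in the cold would then displace the triflate with inversion (SN2 at the carbonyl-activated carbon, no excess bromide left to re-equilibrate) to give cis-bromoketone 18 under kinetic control.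

Step 12 (methylboration). With an aliphatic terminal alkyne, copper acetylide formation may compete and the regiocontrol of borylcupration may be imperfect. The fallback sets out from 13 and returns at 14. Negishi carboalumination (Me3Al, Cp2ZrCl2 catalyst, CH2Cl2) would add methyl and aluminium syn to give [(E)-2-(1,4-dioxaspiro[4.5]decan-8-yl)prop-1-en-1-yl]dimethylalumane F8. Iodinolysis would give 8-[(E)-1-iodoprop-1-en-2-yl]-1,4-dioxaspiro[4.5]decane F9, and Miyaura borylation (PdCl2(PPh3)2, B2pin2, KOPh, toluene, 50 °C) would return to boronate 14.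

Further compounds
F1 | step 8 | [(3S)-3-bromo-2,6-dimethylhept-6-en-2-yl]oxy(trimethyl)silane | C=C(C)CC[C@H](Br)C(C)(C)O[Si](C)(C)C
F2 | step 8 | (3S)-3-bromo-2,6-dimethylhept-6-en-2-ol | C=C(C)CC[C@H](Br)C(C)(C)O
F3 | step 8 | [(2R,5S)-5-bromo-2,6,6-trimethyloxan-2-yl]methylmercury trifluoroacetate | FC(F)(F)C(=O)O[Hg]C[C@@]1(C)CC[C@H](Br)C(C)(C)O1
F4 | step 8 | [(2R,5S)-5-bromo-2,6,6-trimethyloxan-2-yl]methanol | OC[C@@]1(C)CC[C@H](Br)C(C)(C)O1
F5 | step 15 | (2R,4S)-2-(anilinooxy)-4-[(E)-1-(4,4,5,5-tetramethyl-1,3,2-dioxaborolan-2-yl)prop-1-en-2-yl]cyclohexan-1-one | C/C(=C\B1OC(C)(C)C(C)(C)O1)[C@H]1CCC(=O)[C@H](ONc2ccccc2)C1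
F6 | step 15 | (2R,4S)-2-hydroxy-4-[(E)-1-(4,4,5,5-tetramethyl-1,3,2-dioxaborolan-2-yl)prop-1-en-2-yl]cyclohexan-1-one | C/C(=C\B1OC(C)(C)C(C)(C)O1)[C@H]1CCC(=O)[C@H](O)C1
F7 | step 15 | (1R,5S)-2-oxo-5-[(E)-1-(4,4,5,5-tetramethyl-1,3,2-dioxaborolan-2-yl)prop-1-en-2-yl]cyclohexyl trifluoromethanesulfonate | C/C(=C\B1OC(C)(C)C(C)(C)O1)[C@H]1CCC(=O)[C@H](OS(=O)(=O)C(F)(F)F)C1
F8 | step 12 | [(E)-2-(1,4-dioxaspiro[4.5]decan-8-yl)prop-1-en-1-yl]dimethylalumane | C/C(=C\[Al](C)C)C1CCC2(CC1)OCCO2
F9 | step 12 | 8-[(E)-1-iodoprop-1-en-2-yl]-1,4-dioxaspiro[4.5]decane | C/C(=C\I)C1CCC2(CC1)OCCO2
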